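**Plan**

- Retrosynthesis: the MOM group on the ring A phenol is removed last. Ring B is then cut at C1'–C2' and C5'–C6', with SO2 as the extruded bridge, giving an aryl ethynyl ether of ring A and 2,4-dibromothiophene 1,1-dioxide.
- Enabling feature: ring B carries O on C1', Br on C2' and C4', and H on C3', C5' and C6'. C2'–C5' are therefore the four carbons of 2,4-dibromothiophene, and C1'/C6' are the two carbons of an aryloxyacetylene.
- The ynol ether goes back through a 2-bromovinyl ether and a vinyl ether to 3,4-dibromo-2-(methoxymethoxy)phenol. Its second oxygen comes from ortho-formylation and Baeyer–Villiger oxidation of 2,3-dibromophenol.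
- Forward: ring A is bought with both bromines in place and is elaborated only at oxygen, without any organolithium near the aryl bromides. Ring B is the only ring made; the cycloaddition/SO2 loss closes it and the thiophene supplies its two bromines.
- Stereochemistry: there is none to set; the only selectivity that matters is the orientation of the cycloaddition.

Key step: step 8

Remark: the target has no stereocentre and is a single achiral compound, so no enantiocontrol is required; steps 6 and 7 are run back to back so that 9 and 11 are both fresh for step 8.

**Route**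

Step 1
Reactants: 1 2,3-dibromophenol
Product: 2 3,4-dibromo-2-hydroxybenzaldehyde
Conditions: MgCl2 (anhydrous), Et3N, (CH2O)n, THF, reflux; aq. HCl work-up
Reagents that add atoms: paraformaldehyde (formaldehyde), C=O
Why: Magnesium-phenoxide-directed ortho-formylation (Casnati–Skattebøl) can only occur at C6, the one free ortho position, and ortho-halophenols are standard substrates for it.

Step 2
Reactants: 2 3,4-dibromo-2-hydroxybenzaldehyde
Product: 3 3,4-dibromo-2-(methoxymethoxy)benzaldehyde
Conditions: MOMCl, K2CO3, DMF, 0 °C → rt
Reagents that add atoms: chloromethyl methyl ether, COCCl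
Why: Williamson-type O-alkylation of the phenoxide installs an acetal that should survive peracid, copper, bromine at low temperature, alkoxide base and heat, and that falls off with acid at the end.

Step 3
Reactants: 3 3,4-dibromo-2-(methoxymethoxy)benzaldehyde
Product: 5 3,4-dibromo-2-(methoxymethoxy)phenol, via aryl formate 4 (not isolated)
Conditions: mCPBA, CH2Cl2, 0 °C → rt; then K2CO3 (cat.), MeOH, 0 °C
Reagents that add atoms: meta-chloroperoxybenzoic acid, OOC(=O)c1cccc(Cl)c1
Why: Baeyer–Villiger (Dakin-type) oxidation, in which the ortho-alkoxy-substituted aryl group migrates in preference to hydrogen, followed by mild methanolysis of the formate, gives the catechol with its two oxygens already differentiated.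

Step 4
Reactants: 5 3,4-dibromo-2-(methoxymethoxy)phenol
Product: 6 1,2-dibromo-4-(ethenyloxy)-3-(methoxymethoxy)benzene
Conditions: 2,4,6-trivinylcyclotriboroxane·pyridine, Cu(OAc)2, pyridine, CH2Cl2, rt, air
Reagents that add atoms: 2,4,6-trivinylcyclotriboroxane–pyridine complex, C=CB1OB(C=C)OB(C=C)O1.c1ccncc1
Why: Chan–Lam-type copper(II)-mediated O-vinylation of phenols runs at room temperature and leaves aryl bromides and the MOM acetal untouched.

Step 5
Reactants: 6 1,2-dibromo-4-(ethenyloxy)-3-(methoxymethoxy)benzene
Product: 8 (Z)-1,2-dibromo-4-[(2-bromoethenyl)oxy]-3-(methoxymethoxy)benzene, via 1,2-dibromoethyl ether 7 (not isolated)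
Conditions: Br2 (1.0 equiv), CH2Cl2, −78 °C; then i-Pr2NEt, −78 °C → rt
Reagents that add atoms: bromine, BrBr
Why: Bromine adds to the enol ether double bond far faster than it substitutes the dibrominated ring at −78 °C, and amine-promoted dehydrobromination through ionisation of the α-bromo ether is the classical route to 2-bromovinyl ethers, with the Z isomer expected to predominate.

Step 6
Reactants: 8 (Z)-1,2-dibromo-4-[(2-bromoethenyl)oxy]-3-(methoxymethoxy)benzene
Product: 9 1,2-dibromo-4-(ethynyloxy)-3-(methoxymethoxy)benzene
Conditions: KOtBu, THF, −78 → 0 °C
Reagents that add atoms: none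
Why: Anti E2 dehydrobromination of the Z-2-bromovinyl ether (H on the oxygen-bearing carbon trans to Br) is the classical aryloxyacetylene synthesis, and an alkoxide base cannot undergo halogen–metal exchange with the two aryl bromides.

Step 7
Reactants: 10 2,4-dibromothiophene
Product: 11 2,4-dibromothiophene 1,1-dioxide
Conditions: TFAA, urea·H2O2, CH2Cl2/MeCN, 0 °C → rt
Reagents that add atoms: urea–hydrogen peroxide, OO.NC(N)=O (oxygen delivered as trifluoroperacetic acid, OOC(=O)C(F)(F)F, formed in the flask with trifluoroacetic anhydride)
Why: Peracid S-oxidation with trifluoroperacetic acid is the established way to take electron-poor halothiophenes through the sulfoxide to the sulfone, and the product is kept cold and used within a day.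

Step 8
Reactants: 9 1,2-dibromo-4-(ethynyloxy)-3-(methoxymethoxy)benzene; 11 2,4-dibromothiophene 1,1-dioxide
Product: 13 1,2-dibromo-4-(2,4-dibromophenoxy)-3-(methoxymethoxy)benzene, via bicyclic sulfone 12 (not isolated)
Conditions: 11 (1.5 equiv, in portions), toluene, 4 Å MS, 40–70 °C, slow N2 sweep
Reagents that add atoms: none
Why: Proposed new method: the electron-poor diene sulfone 11 and the electron-rich alkyne 9 should undergo an inverse-electron-demand Diels–Alder reaction, the nucleophilic CH terminus of 9 bonding to the unsubstituted C5 of 11 and the oxygen-bearing carbon to C2, to give the 7-thiabicyclo[2.2.1]heptadiene dioxide 12, which loses SO2 cheletropically at once. The closest known reaction type is the Diels–Alder/SO2-extrusion benzannulation of halogenated thiophene 1,1-dioxides with alkynes, together with the inverse-demand cycloadditions of alkoxyalkynes with electron-poor dienes; what is new is the pairing of an aryl ethynyl ether with a thiophene dioxide. Ring B, the only ring made, is closed by an intermolecular [4+2] cycloaddition that forms C1'–C2' and C6'–C5' in one operation, and the extrusion leaves it aromatic without an oxidation step. No stereocentre is created. The step needs one regiochemical orientation, which is favoured twice over: C5 is the less hindered diene terminus, and attack there places the developing negative charge on C4 and C2, both bromine-bearing and C2 also next to the sulfonyl group, whereas attack at C2 would place it on carbons without bromine. It also needs the cross-reaction to outpace self-dimerisation of 11, for which the strongly polarised, unhindered terminal alkyne, moderate temperature and portionwise addition of a modest excess of 11 are relied on.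

Step 9
Reactants: 13 1,2-dibromo-4-(2,4-dibromophenoxy)-3-(methoxymethoxy)benzene
Product: 14 2,3-dibromo-6-(2,4-dibromophenoxy)phenol
Conditions: conc. HCl (cat.), MeOH/THF, 50 °C
Reagents that add atoms: none
Why: Acid-catalysed methanolysis of the MOM acetal frees the phenol, while the diaryl ether and the four aryl bromides are inert to these conditions.

**Compound list**

1 | 2,3-dibromophenol | Oc1cccc(Br)c1Br | starting material
2 | 3,4-dibromo-2-hydroxybenzaldehyde | O=Cc1ccc(Br)c(Br)c1O | intermediate
3 | 3,4-dibromo-2-(methoxymethoxy)benzaldehyde | COCOc1c(C=O)ccc(Br)c1Br | intermediate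
4 | 3,4-dibromo-2-(methoxymethoxy)phenyl formate (not isolated) | O=COc1ccc(Br)c(Br)c1OCOC | intermediate
5 | 3,4-dibromo-2-(methoxymethoxy)phenol | Oc1ccc(Br)c(Br)c1OCOC | intermediate
6 | 1,2-dibromo-4-(ethenyloxy)-3-(methoxymethoxy)benzene | C=COc1ccc(Br)c(Br)c1OCOC | intermediate
7 | 1,2-dibromo-4-(1,2-dibromoethoxy)-3-(methoxymethoxy)benzene (racemic, not isolated) | BrCC(Br)Oc1ccc(Br)c(Br)c1OCOC | intermediate
8 | (Z)-1,2-dibromo-4-[(2-bromoethenyl)oxy]-3-(methoxymethoxy)benzene | Br/C=C\Oc1ccc(Br)c(Br)c1OCOC | intermediate
9 | 1,2-dibromo-4-(ethynyloxy)-3-(methoxymethoxy)benzene | C#COc1ccc(Br)c(Br)c1OCOC | intermediate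
10 | 2,4-dibromothiophene | Brc1csc(Br)c1 | starting material
11 | 2,4-dibromothiophene 1,1-dioxide | O=S1(=O)C=C(Br)C=C1Br | intermediate
12 | 1,5-dibromo-2-[3,4-dibromo-2-(methoxymethoxy)phenoxy]-7-thiabicyclo[2.2.1]hepta-2,5-diene 7,7-dioxide (racemic, bridgehead configuration fixed by the bridge, not isolated) | O=S1(=O)C2(Br)C=C(Br)C1C=C2Oc1ccc(Br)c(Br)c1OCOC | intermediate
13 | 1,2-dibromo-4-(2,4-dibromophenoxy)-3-(methoxymethoxy)benzene | COCOc1c(Oc2ccc(Br)cc2Br)ccc(Br)c1Br | intermediate
14 | 2,3-dibromo-6-(2,4-dibromophenoxy)phenol | Oc1c(Oc2ccc(Br)cc2Br)ccc(Br)c1Br | target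

**Step count**

Total steps: 9. Longest linear sequence: 8 (steps 1–6, 8, 9 from 2,3-dibromophenol); step 7 is a one-step side branch.

**Steps most likely to fail**

Step 8 (proposed new method). The cycloaddition may be outrun by self-dimerisation of the dioxide, the terminal ynol ether may polymerise or be hydrolysed by adventitious acid, or the addends may combine in the other orientation and give the 3,5-dibromophenyl ether. The fallback uses the established diaryliodonium route to brominated diphenyl ethers; it sets out from phenol 5 and returns at 13. 1,3-Dibromobenzene is treated with iodyl sulfate in sulfuric acid and then with chloride to give bis(2,4-dibromophenyl)iodonium chloride F1. The sodium phenoxide of 5 (NaOH, water/dioxane, reflux) is then O-arylated by F1 through ligand coupling at iodine(III). The MOM acetal is stable to base, so 13 should result directly and step 9 follows unchanged.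

Step 7. Oxidation may stall at the sulfoxide, which dimerises readily, or the dioxide itself may undergo Diels–Alder self-dimerisation with SO2 loss during concentration and storage. The fallback keeps the same two bond formations but changes the diene; it sets out from 9 and returns at 13. Ynol ether 9 is heated in toluene at 80–100 °C with 3,5-dibromo-2H-pyran-2-one (O=c1occ(Br)cc1Br, available commercially or in one step from coumalic acid), a bench-stable ambiphilic diene. The nucleophilic CH terminus should bond to C6 of the pyrone and the oxygen-bearing carbon to C3, giving the bridged lactone 4,7-dibromo-5-[3,4-dibromo-2-(methoxymethoxy)phenoxy]-2-oxabicyclo[2.2.2]octa-5,7-dien-3-one F2. F2 should extrude CO2 under the reaction conditions and deliver the same 2,4-dibromophenyl ether 13.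

Step 6. Elimination may be incomplete for any E isomer carried over from step 5, tert-butoxide may add to the new alkyne, and the terminal ynol ether may polymerise on concentration. The fallback uses the bromovinyl ether as an alkyne surrogate; it sets out from 8 and returns at 13. Heating 8 with 11 in toluene should give the bridged sulfone 1,3,5-tribromo-6-[3,4-dibromo-2-(methoxymethoxy)phenoxy]-7-thiabicyclo[2.2.1]hept-2-ene 7,7-dioxide F3 with the same orientation as in step 8. Loss of SO2 from F3 should give 1,2-dibromo-3-(methoxymethoxy)-4-{[cis-2,4,6-tribromocyclohexa-2,4-dien-1-yl]oxy}benzene F4. Treatment of F4 with DBU should then aromatise ring B by anti elimination of HBr to give 13, since bromide is a far better leaving group than the aryloxide. This variant is expected to be slower than the alkyne cycloaddition because 8 is less electron-rich than 9.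

**Further compounds**

F1 | step 8 | bis(2,4-dibromophenyl)iodonium chloride | Brc1ccc([I+]c2ccc(Br)cc2Br)c(Br)c1.[Cl-]
F2 | step 7 | 4,7-dibromo-5-[3,4-dibromo-2-(methoxymethoxy)phenoxy]-2-oxabicyclo[2.2.2]octa-5,7-dien-3-one (racemic, not isolated) | O=C1OC2C=C(Oc3ccc(Br)c(Br)c3OCOC)C1(Br)C=C2Br
F3 | step 6 | 1,3,5-tribromo-6-[3,4-dibromo-2-(methoxymethoxy)phenoxy]-7-thiabicyclo[2.2.1]hept-2-ene 7,7-dioxide (racemic, 5,6-cis, endo/exo not assigned, not isolated) | O=S1(=O)C2(Br)C=C(Br)C1C(Br)C2Oc1ccc(Br)c(Br)c1OCOC
F4 | step 6 | 1,2-dibromo-3-(methoxymethoxy)-4-{[cis-2,4,6-tribromocyclohexa-2,4-dien-1-yl]oxy}benzene (racemic, one enantiomer drawn) | Br[C@H]1C=C(Br)C=C(Br)[C@H]1Oc1ccc(Br)c(Br)c1OCOC
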